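**Retrosynthetic overview**
- The target is unmasked last from its allyl ester / aryl silyl ether; the two prenyl groups come from double ortho-C-prenylation of the ring-A phenol, whose para position is blocked by the ester.
- Ring A is the only ring built (ring B is bought). It is made by an Alder–Rickert benzannulation of an alk-2-ynoate with 1-methoxy-3-(trimethylsilyloxy)cyclohexa-1,3-diene, which sets ester, ortho-OMe, para-OH and ortho-alkyl in one operation.
- The key C–C bond is ring carbon C6 to the first CH2 of the ethylene bridge. It is made from the dianion of propiolic acid, a d3 donor (β-acyl-vinyl anion, a homoenolate-type synthon at the alkyne oxidation level), and a primary bromide.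
- Both carbons joined in that step are acceptors by nature: the β/ortho carbon of the future benzoate and the CH2–Br carbon.
- Order: ring B from commercial 4-(2-bromoethyl)phenol, key alkylation, ring A formed de novo, prenylation, deprotection.

Assumption: the target has no stereocentre and no stereogenic double bond, so "single enantiomer" is taken to mean the one achiral compound drawn.

**Step 1**
Reactants: 1 4-(2-bromoethyl)phenol
Product: 2 [4-(2-bromoethyl)phenoxy](tert-butyl)dimethylsilane
Conditions: TBSCl (1.1 eq), imidazole (1.5 eq), CH2Cl2, 0 °C to rt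
Reagents that add atoms: tert-butyl(chloro)dimethylsilane (TBSCl), CC(C)(C)[Si](C)(C)Cl
Why: Imidazole-promoted O-silylation masks the phenol so that it survives the dianion, the cycloaddition and NaH, while the primary bromide is untouched under these near-neutral conditions.

**Step 2 (key step)**
Reactants: 2 [4-(2-bromoethyl)phenoxy](tert-butyl)dimethylsilane; 3 propiolic acid
Product: 6 allyl 5-[4-(tert-butyldimethylsilyloxy)phenyl]pent-2-ynoate, via dilithium propiolate 4 (not isolated), via lithium pent-2-ynoate salt 5 (not isolated)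
Conditions: 3 (1.2 eq), n-BuLi (2.4 eq), THF/HMPA 4:1, −78 °C; then 2 (1.0 eq), −78 °C to rt; then allyl bromide (3 eq), rt
Reagents that add atoms: allyl bromide (3-bromoprop-1-ene), C=CCBr
Why: SN2 alkylation of the acetylide carbon of the propiolic acid dianion (a known three-carbon d3 nucleophile) by the primary bromide joins two carbons that are both acceptors by nature, and the resulting lithium carboxylate is O-allylated in the same flask.

**Step 3**
Reactants: 7 3-methoxycyclohex-2-en-1-one
Product: 9 1-methoxy-3-(trimethylsilyloxy)cyclohexa-1,3-diene, via lithium dienolate 8 (not isolated)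
Conditions: LDA (commercial solution, 1.1 eq), THF, −78 °C; TMSCl (1.3 eq), −78 to 0 °C; non-aqueous work-up, distil
Reagents that add atoms: chlorotrimethylsilane (TMSCl), C[Si](C)(C)Cl
Why: Kinetic α'-deprotonation of the vinylogous ester by LDA followed by O-silylation (silyl enol ether formation) gives the cross-conjugated 2-silyloxy diene.

**Step 4**
Reactants: 6 allyl 5-[4-(tert-butyldimethylsilyloxy)phenyl]pent-2-ynoate; 9 1-methoxy-3-(trimethylsilyloxy)cyclohexa-1,3-diene
Product: 12 allyl 2-{2-[4-(tert-butyldimethylsilyloxy)phenyl]ethyl}-4-hydroxy-6-methoxybenzoate, via bicyclo[2.2.2]octadiene cycloadduct 10 (not isolated), via aryl trimethylsilyl ether 11 (not isolated)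
Conditions: 9 (3 eq), o-xylene, BHT (cat.), sealed tube, 140 °C then 185 °C; then 1 M HCl/THF, 0 °C, 10 min
Reagents that add atoms: none
Why: Diels–Alder/Alder–Rickert benzannulation in which the nucleophilic C4 terminus of the diene bonds to the β-carbon of the ynoate, so OMe ends up ortho and OSiMe3 para to the ester; retro-Diels–Alder loss of ethene aromatises the adduct and brief dilute acid cleaves only the aryl trimethylsilyl ether.

**Step 5**
Reactants: 12 allyl 2-{2-[4-(tert-butyldimethylsilyloxy)phenyl]ethyl}-4-hydroxy-6-methoxybenzoate; 13 prenyl bromide (1-bromo-3-methylbut-2-ene)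
Product: 15 allyl 2-{2-[4-(tert-butyldimethylsilyloxy)phenyl]ethyl}-4-hydroxy-6-methoxy-3,5-bis(3-methylbut-2-en-1-yl)benzoate, via 3-prenyl phenol 14 (not isolated)
Conditions: NaH (2.2 eq), toluene, 0 °C to rt; 13 (2.4 eq), rt to 45 °C
Reagents that add atoms: none
Why: Ortho-C-alkylation of the sodium phenoxide with prenyl bromide in a non-polar solvent (phenoxide C-prenylation), where the para position is blocked by the ester so only C3 and C5 can be alkylated; no stereocentre is formed.

**Step 6**
Reactants: 15 allyl 2-{2-[4-(tert-butyldimethylsilyloxy)phenyl]ethyl}-4-hydroxy-6-methoxy-3,5-bis(3-methylbut-2-en-1-yl)benzoate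
Product: 17 4-hydroxy-2-[2-(4-hydroxyphenyl)ethyl]-6-methoxy-3,5-bis(3-methylbut-2-en-1-yl)benzoic acid, via desilylated allyl ester 16 (not isolated)
Conditions: K2CO3 (3 eq), degassed MeOH, rt, 3 h; then Pd(PPh3)4 (5 mol%), rt; cold 1 M HCl to pH 3, 0 °C
Reagents that add atoms: none
Why: K2CO3/MeOH methanolysis removes the aryl silyl ether and Pd(0)-catalysed Tsuji–Trost deallylation (methoxide as allyl acceptor) frees the doubly ortho-substituted acid without ester hydrolysis, leaving the prenyl groups and the aryl methyl ether intact.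

**Compound list**
1 | 4-(2-bromoethyl)phenol | Oc1ccc(CCBr)cc1 | starting material
2 | [4-(2-bromoethyl)phenoxy](tert-butyl)dimethylsilane | CC(C)(C)[Si](C)(C)Oc1ccc(CCBr)cc1 | intermediate
3 | propiolic acid (prop-2-ynoic acid) | C#CC(=O)O | starting material
4 | dilithium propiolate (dianion of propiolic acid) | [Li+].[Li+].[C-]#CC(=O)[O-] | intermediate (not isolated)
5 | lithium 5-[4-(tert-butyldimethylsilyloxy)phenyl]pent-2-ynoate | [Li+].[O-]C(=O)C#CCCc1ccc(O[Si](C)(C)C(C)(C)C)cc1 | intermediate (not isolated)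
6 | allyl (prop-2-en-1-yl) 5-[4-(tert-butyldimethylsilyloxy)phenyl]pent-2-ynoate | C=CCOC(=O)C#CCCc1ccc(O[Si](C)(C)C(C)(C)C)cc1 | intermediate
7 | 3-methoxycyclohex-2-en-1-one | COC1=CC(=O)CCC1 | starting material
8 | lithium 5-methoxycyclohexa-1,5-dien-1-olate | [Li+].COC1=CC([O-])=CCC1 | intermediate (not isolated)
9 | 1-methoxy-3-(trimethylsilyloxy)cyclohexa-1,3-diene | COC1=CC(O[Si](C)(C)C)=CCC1 | intermediate
10 | allyl 3-{2-[4-(tert-butyldimethylsilyloxy)phenyl]ethyl}-1-methoxy-5-(trimethylsilyloxy)bicyclo[2.2.2]octa-2,5-diene-2-carboxylate | COC12CCC(C(O[Si](C)(C)C)=C1)C(CCc1ccc(O[Si](C)(C)C(C)(C)C)cc1)=C2C(=O)OCC=C | intermediate (not isolated)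
11 | allyl 2-{2-[4-(tert-butyldimethylsilyloxy)phenyl]ethyl}-6-methoxy-4-(trimethylsilyloxy)benzoate | C=CCOC(=O)c1c(OC)cc(O[Si](C)(C)C)cc1CCc1ccc(O[Si](C)(C)C(C)(C)C)cc1 | intermediate (not isolated)
12 | allyl 2-{2-[4-(tert-butyldimethylsilyloxy)phenyl]ethyl}-4-hydroxy-6-methoxybenzoate | C=CCOC(=O)c1c(OC)cc(O)cc1CCc1ccc(O[Si](C)(C)C(C)(C)C)cc1 | intermediate
13 | prenyl bromide (1-bromo-3-methylbut-2-ene) | CC(C)=CCBr | starting material
14 | allyl 6-{2-[4-(tert-butyldimethylsilyloxy)phenyl]ethyl}-4-hydroxy-2-methoxy-3-(3-methylbut-2-en-1-yl)benzoate | C=CCOC(=O)c1c(OC)c(CC=C(C)C)c(O)cc1CCc1ccc(O[Si](C)(C)C(C)(C)C)cc1 | intermediate (not isolated)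
15 | allyl 2-{2-[4-(tert-butyldimethylsilyloxy)phenyl]ethyl}-4-hydroxy-6-methoxy-3,5-bis(3-methylbut-2-en-1-yl)benzoate | C=CCOC(=O)c1c(OC)c(CC=C(C)C)c(O)c(CC=C(C)C)c1CCc1ccc(O[Si](C)(C)C(C)(C)C)cc1 | intermediate
16 | allyl 4-hydroxy-2-[2-(4-hydroxyphenyl)ethyl]-6-methoxy-3,5-bis(3-methylbut-2-en-1-yl)benzoate | C=CCOC(=O)c1c(OC)c(CC=C(C)C)c(O)c(CC=C(C)C)c1CCc1ccc(O)cc1 | intermediate (not isolated)
17 | 4-hydroxy-2-[2-(4-hydroxyphenyl)ethyl]-6-methoxy-3,5-bis(3-methylbut-2-en-1-yl)benzoic acid (CNP0254933.0) | COc1c(CC=C(C)C)c(O)c(CC=C(C)C)c(CCc2ccc(O)cc2)c1C(=O)O | target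

**Step count**
Total: 6 steps. Longest linear sequence: 5 steps (steps 1, 2, 4, 5, 6); step 3 is the side branch that supplies the diene.

**Three steps most likely to fail**

Step 2 (key alkylation). The dianion 4 is poorly soluble and only moderately nucleophilic, and E2 of bromide 2 to the styrene competes. The fallback keeps the same bond and donor carbon but carries the carboxyl as an orthoester, which makes the donor an ordinary, soluble lithium acetylide. It sets out from 2. Alkylation with lithiated commercial 3,3,3-triethoxyprop-1-yne (n-BuLi, THF/DMPU, −78 °C to rt) gives tert-butyl(dimethyl)[4-(5,5,5-triethoxypent-3-yn-1-yl)phenoxy]silane F1. PPTS in wet ethanol at rt then gives ethyl 5-[4-(tert-butyldimethylsilyloxy)phenyl]pent-2-ynoate F2. Titanate-catalysed transesterification with allyl alcohol (Ti(OiPr)4 cat., 80 °C) comes back to the route at 6.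

Step 4 (benzannulation). The β-alkyl ynoate is a sluggish dienophile, and the high temperature needed for ethene extrusion invites 1,5-H shifts in the cyclic diene. The fallback uses an acyclic ketene-acetal diene whose adduct aromatises by elimination rather than cycloreversion. It sets out from 6. Acetyl chloride and 1,1-dimethoxyethene (2 eq, Et2O, 0 °C) give 4,4-dimethoxybut-3-en-2-one F3. TMSCl/Et3N/ZnCl2 (cat.) converts it into 1,1-dimethoxy-3-(trimethylsilyloxy)buta-1,3-diene F4. Heating F4 with 6 (toluene, 110–130 °C) gives allyl 2-{2-[4-(tert-butyldimethylsilyloxy)phenyl]ethyl}-6,6-dimethoxy-4-(trimethylsilyloxy)cyclohexa-1,4-diene-1-carboxylate F5, which loses methanol in the flask and comes back to the route at 11. The acid work-up of step 4 then gives 12.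

Step 5 (double C-prenylation). O-prenylation, over-alkylation to dienones and the hindered C5 position can keep the yield low. The fallback installs both prenyl groups by cross-coupling. It sets out from 12. NBS (2.05 eq, MeCN, −20 °C) gives allyl 3,5-dibromo-6-{2-[4-(tert-butyldimethylsilyloxy)phenyl]ethyl}-4-hydroxy-2-methoxybenzoate F6. Double Stille coupling with tributyl(3-methylbut-2-en-1-yl)stannane (Pd2(dba)3/P(t-Bu)3, CsF, dioxane, 90 °C) comes back to the route at 15.

**Further compounds**
F1 | step 2 | tert-butyl(dimethyl)[4-(5,5,5-triethoxypent-3-yn-1-yl)phenoxy]silane | CCOC(OCC)(OCC)C#CCCc1ccc(O[Si](C)(C)C(C)(C)C)cc1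
F2 | step 2 | ethyl 5-[4-(tert-butyldimethylsilyloxy)phenyl]pent-2-ynoate | CCOC(=O)C#CCCc1ccc(O[Si](C)(C)C(C)(C)C)cc1
F3 | step 4 | 4,4-dimethoxybut-3-en-2-one | CC(=O)C=C(OC)OC
F4 | step 4 | 1,1-dimethoxy-3-(trimethylsilyloxy)buta-1,3-diene | C=C(O[Si](C)(C)C)C=C(OC)OC
F5 | step 4 | allyl 2-{2-[4-(tert-butyldimethylsilyloxy)phenyl]ethyl}-6,6-dimethoxy-4-(trimethylsilyloxy)cyclohexa-1,4-diene-1-carboxylate | C=CCOC(=O)C1=C(CCc2ccc(O[Si](C)(C)C(C)(C)C)cc2)CC(O[Si](C)(C)C)=CC1(OC)OC
F6 | step 5 | allyl 3,5-dibromo-6-{2-[4-(tert-butyldimethylsilyloxy)phenyl]ethyl}-4-hydroxy-2-methoxybenzoate | C=CCOC(=O)c1c(OC)c(Br)c(O)c(Br)c1CCc1ccc(O[Si](C)(C)C(C)(C)C)cc1
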